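## Retrosynthetic overview

1. Lignan numbering: C7 carbinol CH, C8 its ring CH, C9 the OCH2 next to C8; C7' benzylic CH2, C8' its ring CH, C9' the OCH2 next to C8'. The route rests on one feature: the oxolane ring O–C9–C8–C8'–C9' has two unsubstituted OCH2 groups and cis side chains at C8 and C8', and O7, C7, C8, C8' and C7' can form a second five-membered ring.
2. Endgame: C7'H2 comes from C7'=O. The C7'–aryl bond comes from ArMgBr and a Weinreb amide. The amide comes from a cis-fused furo[3,4-c]furan-1-one in which O7 is acylated by C7', which is allowed because both aryl groups are the same guaiacyl unit.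
3. Key disconnection: C8–C9 and C8'–C9' are cut together, giving CH2=O(+)–CH2(−) and the C8=C8' bond of an (S)-5-arylfuran-2(5H)-one.
4. The butenolide comes from a Z-hydroxy enoate, made by semi-hydrogenation of a propargylic alcohol. That alcohol comes from asymmetric alkynylation of O-benzylvanillin with methyl propiolate. This sets C7, and C8 and C8' are relayed from it.
5. Ring order: the temporary butenolide ring first, the oxolane second (key step), then the lactone ring is opened.

Key step: step 5

Assumption: the (R)-propargylic alcohol requires acetylide delivery to the Si face of the aldehyde, and the (S,S)-ProPhenol ligand is assumed to do this. The sense is checked on the propargylic alcohol by MTPA ester analysis, and the equally available (R,R)-ligand is used instead, with no other change, if the opposite sense is found.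

## Route

Step 1
Reactants: 1 vanillin
Product: 2 4-(benzyloxy)-3-methoxybenzaldehyde
Conditions: BnBr, K2CO3, DMF, rt
Reagents that add atoms: benzyl bromide, BrCc1ccccc1
Why: Williamson ether synthesis on an acidic para-formyl phenol is reliable, and the benzyl ether is chosen because it resists fluoride, organometallic reagents and tin hydride and leaves by hydrogenolysis at the end.

Step 2
Reactants: 2 4-(benzyloxy)-3-methoxybenzaldehyde; 3 methyl propiolate
Product: 5 methyl (R)-4-[4-(benzyloxy)-3-methoxyphenyl]-4-hydroxybut-2-ynoate, via methylzinc acetylide 4 (not isolated)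
Conditions: Me2Zn, (S,S)-ProPhenol (10 mol %), Ph3P=O (20 mol %), toluene, 0–4 °C; aq NH4Cl
Reagents that add atoms: none
Why: In this catalytic asymmetric alkynylation of an aromatic aldehyde, Me2Zn deprotonates the acidic propiolate C–H and the dinuclear zinc–ProPhenol complex holds aldehyde and acetylide on neighbouring zinc atoms, so that delivery to the Si face sets C7 as R (the alkynyl carbon outranks the aryl carbon here).

Step 3
Reactants: 5 methyl (R)-4-[4-(benzyloxy)-3-methoxyphenyl]-4-hydroxybut-2-ynoate
Product: 7 (S)-5-[4-(benzyloxy)-3-methoxyphenyl]furan-2(5H)-one, via Z-hydroxy enoate 6 (not isolated)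
Conditions: H2 (1 atm), Pd/CaCO3 poisoned with Pb(OAc)2, quinoline, EtOAc, rt; then PPTS (cat.), CH2Cl2, rt
Reagents that add atoms: none
Why: Lindlar-type syn semi-hydrogenation stops at the Z-enoate, whose C7 hydroxyl lies next to the ester and lactonises by intramolecular transesterification under almost neutral conditions, while C7 is untouched and its descriptor changes from R to S only because the alkenyl carbon ranks below the aryl carbon.

Step 4
Reactants: 8 (trimethylsilyl)methanol
Product: 9 chloromethyl (trimethylsilyl)methyl ether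
Conditions: (CH2O)n, HCl (g), CH2Cl2, 0 °C; MgSO4; distillation
Reagents that add atoms: paraformaldehyde (as formaldehyde), C=O; hydrogen chloride, Cl
Why: In this classical chloromethyl ether synthesis the hemiacetal of the alcohol and formaldehyde is converted by HCl through the oxocarbenium ion into the α-chloro ether, and the C–Si bond of an α-silyl carbinol is not attacked by cold HCl.

Step 5
Reactants: 7 (S)-5-[4-(benzyloxy)-3-methoxyphenyl]furan-2(5H)-one; 9 chloromethyl (trimethylsilyl)methyl ether
Product: 11 (3S,3aR,6aS)-3-[4-(benzyloxy)-3-methoxyphenyl]tetrahydro-1H,3H-furo[3,4-c]furan-1-one, via parent carbonyl ylide 10 (not isolated)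
Conditions: 9 (4 equiv), dried CsF (5 equiv, added in portions to 7 + 9), MeCN, 0 °C → rt
Reagents that add atoms: none
Why: The α-chloro ether 9 ionises reversibly to Me3SiCH2–O(+)=CH2, fluoride removes silicon (a silicon-based 1,3-elimination), and the resulting ylide 10, a four-electron C–O–C dipole with a high HOMO, adds in one concerted suprafacial [π4s+π2s] event to the low-LUMO C8=C8' bond of 7. The closest known reaction types are the fluoride-induced release of non-stabilised carbonyl ylides from chloromethyl silylmethyl ethers with (3+2) addition to acrylates, maleates, fumarates and enones, and the anti-selective addition of other 1,3-dipoles (diazoalkanes, nitrile oxides, azomethine ylides) to 5-substituted furan-2(5H)-ones. The oxolane ring (O, C9, C8, C8', C9') is closed intermolecularly by simultaneous formation of C8–C9 and C8'–C9', so no chain cyclisation mode applies and the symmetrical dipole raises no regiochemical question. C8 is set by approach of the dipole to the face of the flat butenolide opposite the C7 aryl group, and C8' follows from C8 because the addition is suprafacial on an alkene that the lactone ring locks cis, which gives the cis-fused bicycle with the aryl group on its convex face. The step needs π-facial selectivity (secured by the aryl group on the carbon next to the reacting C8), chemoselectivity for the conjugated alkene over the lactone carbonyl and the arenes (secured by the nucleophilic character of the dipole), and retention of configuration at the acidic C7–H. The last point is addressed by feeding the sparingly soluble CsF in portions into a solution that always holds excess 9, so that fluoride is used up at silicon rather than acting as a base, and the enantiomeric purity of 11 and of recovered 7 is to be checked by chiral HPLC.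

Step 6
Reactants: 11 (3S,3aR,6aS)-3-[4-(benzyloxy)-3-methoxyphenyl]tetrahydro-1H,3H-furo[3,4-c]furan-1-one
Product: 12 (3S,4R)-4-{(S)-[4-(benzyloxy)-3-methoxyphenyl](hydroxy)methyl}-N-methoxy-N-methyloxolane-3-carboxamide
Conditions: MeNH(OMe)·HCl, Me3Al, CH2Cl2, 0 °C → rt; aq potassium sodium tartrate; used crude
Reagents that add atoms: N,O-dimethylhydroxylamine hydrochloride, CNOC.Cl
Why: In this Weinreb aminolysis of a lactone the aluminium amide activates the carbonyl and holds the released C7 alkoxide, no stereocentre is touched, and the crude hydroxy amide is carried on at once because it can close back to 11.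

Step 7
Reactants: 12 (3S,4R)-4-{(S)-[4-(benzyloxy)-3-methoxyphenyl](hydroxy)methyl}-N-methoxy-N-methyloxolane-3-carboxamide
Product: 13 (3S,4R)-4-{(S)-[4-(benzyloxy)-3-methoxyphenyl][(tert-butyldimethylsilyl)oxy]methyl}-N-methoxy-N-methyloxolane-3-carboxamide
Conditions: TBSOTf, 2,6-lutidine, CH2Cl2, −78 → 0 °C
Reagents that add atoms: tert-butyldimethylsilyl trifluoromethanesulfonate, CC(C)(C)[Si](C)(C)OS(=O)(=O)C(F)(F)F
Why: Silylation of a hindered secondary alcohol with a silyl triflate and a non-nucleophilic base is fast at low temperature and so outruns relactonisation, and the silyl ether marks O7 so that only C7' is deoxygenated later.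

Step 8
Reactants: 14 4-bromo-2-methoxyphenol
Product: 15 1-(benzyloxy)-4-bromo-2-methoxybenzene
Conditions: BnBr, K2CO3, DMF, rt
Reagents that add atoms: benzyl bromide, BrCc1ccccc1
Why: Williamson ether synthesis masks the phenol, which would otherwise quench the arylmagnesium reagent, with the same group as on the other arene so that one final operation frees both.

Step 9
Reactants: 13 (3S,4R)-4-{(S)-[4-(benzyloxy)-3-methoxyphenyl][(tert-butyldimethylsilyl)oxy]methyl}-N-methoxy-N-methyloxolane-3-carboxamide; 15 1-(benzyloxy)-4-bromo-2-methoxybenzene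
Product: 17 [4-(benzyloxy)-3-methoxyphenyl][(3S,4R)-4-{(S)-[4-(benzyloxy)-3-methoxyphenyl][(tert-butyldimethylsilyl)oxy]methyl}oxolan-3-yl]methanone, via arylmagnesium bromide 16 (not isolated)
Conditions: 15, Mg, I2 (crystal), THF, reflux; then 13, THF, 0 °C → rt; cold aq NH4Cl
Reagents that add atoms: none
Why: In the Weinreb ketone synthesis ArMgBr adds once to give a magnesium-chelated tetrahedral intermediate that neither collapses nor enolises before the cold, mildly acidic quench, so over-addition is excluded and the cis C8' centre next to the new carbonyl sees as little base as possible.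

Step 10
Reactants: 17 [4-(benzyloxy)-3-methoxyphenyl][(3S,4R)-4-{(S)-[4-(benzyloxy)-3-methoxyphenyl][(tert-butyldimethylsilyl)oxy]methyl}oxolan-3-yl]methanone
Product: 18 the corresponding C7' secondary alcohol (C7 S, C8 R, C8' S; both C7' epimers accepted)
Conditions: iBu2AlH, CH2Cl2, −78 °C; aq potassium sodium tartrate
Reagents that add atoms: none
Why: Hydride reduction of the aryl ketone with the Lewis-acidic, non-basic iBu2AlH at −78 °C avoids enolisation at C8', and the configuration of the new C7' carbinol does not matter because this carbon becomes CH2 two steps later.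

Step 11
Reactants: 18 C7' secondary alcohol
Product: 20 O-(C7') S-methyl dithiocarbonate (xanthate) of 18, via sodium xanthate salt 19 (not isolated)
Conditions: NaN(SiMe3)2, THF, −78 °C; CS2; MeI, −78 → 0 °C
Reagents that add atoms: carbon disulfide, S=C=S; iodomethane, CI
Why: In this xanthate formation (first half of the Barton–McCombie deoxygenation) the small electrophile CS2 reaches the crowded alkoxide, which is made and trapped at −78 °C to suppress silyl transfer from O7 to O7', and S-methylation then gives the radical precursor.

Step 12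
Reactants: 20 xanthate of 18
Product: 21 (7S,8R,8'S)-4,4'-bis(benzyloxy)-7-[(tert-butyldimethylsilyl)oxy]-3,3'-dimethoxy-9,9'-epoxylignan
Conditions: Bu3SnH, Et3B (cat.), air, toluene, rt
Reagents that add atoms: none
Why: In the Barton–McCombie deoxygenation the stannyl radical adds to the thiocarbonyl sulfur and the C7'–O bond fragments readily to a benzylic radical that takes hydrogen from Bu3SnH, the neutral chain leaves the acid-labile C7 silyl ether, the benzyl ethers and the three stereocentres alone, and initiation by Et3B and air at room temperature avoids thermal Chugaev elimination.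

Step 13
Reactants: 21 (7S,8R,8'S)-4,4'-bis(benzyloxy)-7-[(tert-butyldimethylsilyl)oxy]-3,3'-dimethoxy-9,9'-epoxylignan
Product: 22 (S)-[4-(benzyloxy)-3-methoxyphenyl]{(3R,4S)-4-[4-(benzyloxy)-3-methoxybenzyl]oxolan-3-yl}methanol
Conditions: Bu4NF, THF, 0 °C → rt
Reagents that add atoms: none
Why: Fluoride-induced desilylation is driven by the strong Si–F bond and is run while both phenols are still benzylated, so that no phenoxide can expel O7 through a para-quinone methide and C7 keeps its configuration.

Step 14
Reactants: 22 (S)-[4-(benzyloxy)-3-methoxyphenyl]{(3R,4S)-4-[4-(benzyloxy)-3-methoxybenzyl]oxolan-3-yl}methanol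
Product: 23 4-[(S)-hydroxy{(3R,4S)-4-[(4-hydroxy-3-methoxyphenyl)methyl]oxolan-3-yl}methyl]-2-methoxyphenol (target, 7S,8R,8'S)
Conditions: H2 (1 atm), Pd/C, EtOAc, rt, stopped after uptake of two equivalents of H2
Reagents that add atoms: none
Why: Catalytic hydrogenolysis of aryl benzyl ethers over Pd/C in a neutral aprotic solvent is much faster than cleavage of a secondary benzylic C–OH bond, so a monitored reaction should free both phenols and leave C7–OH and all stereocentres untouched.

## Compound list

1 | vanillin | COc1cc(C=O)ccc1O | starting material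
2 | 4-(benzyloxy)-3-methoxybenzaldehyde | COc1cc(C=O)ccc1OCc1ccccc1 | intermediate
3 | methyl propiolate | C#CC(=O)OC | starting material
4 | methylzinc acetylide of methyl propiolate | C[Zn]C#CC(=O)OC | intermediate
5 | methyl (R)-4-[4-(benzyloxy)-3-methoxyphenyl]-4-hydroxybut-2-ynoate | COC(=O)C#C[C@H](O)c1ccc(OCc2ccccc2)c(OC)c1 | intermediate
6 | methyl (S,Z)-4-[4-(benzyloxy)-3-methoxyphenyl]-4-hydroxybut-2-enoate | COC(=O)/C=C\[C@H](O)c1ccc(OCc2ccccc2)c(OC)c1 | intermediate
7 | (S)-5-[4-(benzyloxy)-3-methoxyphenyl]furan-2(5H)-one | O=C1C=C[C@H](O1)c1ccc(OCc2ccccc2)c(OC)c1 | intermediate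
8 | (trimethylsilyl)methanol | C[Si](C)(C)CO | starting material
9 | chloromethyl (trimethylsilyl)methyl ether | C[Si](C)(C)COCCl | intermediate
10 | parent carbonyl ylide, CH2=O(+)–CH2(−) | C=[O+][CH2-] | intermediate
11 | (3S,3aR,6aS)-3-[4-(benzyloxy)-3-methoxyphenyl]tetrahydro-1H,3H-furo[3,4-c]furan-1-one | O=C3[C@@H]2COC[C@@H]2[C@H](O3)c2ccc(OCc4ccccc4)c(OC)c2 | intermediate
12 | (3S,4R)-4-{(S)-[4-(benzyloxy)-3-methoxyphenyl](hydroxy)methyl}-N-methoxy-N-methyloxolane-3-carboxamide | CON(C)C(=O)[C@@H]1COC[C@@H]1[C@H](O)c1ccc(OCc2ccccc2)c(OC)c1 | intermediate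
13 | O7-TBS ether of 12 | CON(C)C(=O)[C@@H]1COC[C@@H]1[C@H](O[Si](C)(C)C(C)(C)C)c1ccc(OCc2ccccc2)c(OC)c1 | intermediate
14 | 4-bromo-2-methoxyphenol | COc1cc(Br)ccc1O | starting material
15 | 1-(benzyloxy)-4-bromo-2-methoxybenzene | COc1cc(Br)ccc1OCc1ccccc1 | intermediate
16 | [4-(benzyloxy)-3-methoxyphenyl]magnesium bromide | COc1cc([Mg]Br)ccc1OCc1ccccc1 | intermediate
17 | C7' aryl ketone (C7 S, C8 R, C8' S), O7-TBS | O=C(c1ccc(OCc2ccccc2)c(OC)c1)[C@@H]1COC[C@@H]1[C@H](O[Si](C)(C)C(C)(C)C)c1ccc(OCc2ccccc2)c(OC)c1 | intermediate
18 | C7' alcohol (both C7' epimers), O7-TBS | OC(c1ccc(OCc2ccccc2)c(OC)c1)[C@@H]1COC[C@@H]1[C@H](O[Si](C)(C)C(C)(C)C)c1ccc(OCc2ccccc2)c(OC)c1 | intermediate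
19 | sodium O-(C7') dithiocarbonate of 18 | [Na+].[S-]C(=S)OC(c1ccc(OCc2ccccc2)c(OC)c1)[C@@H]1COC[C@@H]1[C@H](O[Si](C)(C)C(C)(C)C)c1ccc(OCc2ccccc2)c(OC)c1 | intermediate
20 | O-(C7') S-methyl dithiocarbonate of 18 | CSC(=S)OC(c1ccc(OCc2ccccc2)c(OC)c1)[C@@H]1COC[C@@H]1[C@H](O[Si](C)(C)C(C)(C)C)c1ccc(OCc2ccccc2)c(OC)c1 | intermediate
21 | (7S,8R,8'S)-4,4'-bis(benzyloxy)-7-[(tert-butyldimethylsilyl)oxy]-3,3'-dimethoxy-9,9'-epoxylignan | COc1cc(C[C@@H]2COC[C@@H]2[C@H](O[Si](C)(C)C(C)(C)C)c2ccc(OCc3ccccc3)c(OC)c2)ccc1OCc1ccccc1 | intermediate
22 | (S)-[4-(benzyloxy)-3-methoxyphenyl]{(3R,4S)-4-[4-(benzyloxy)-3-methoxybenzyl]oxolan-3-yl}methanol | COc1cc(C[C@@H]2COC[C@@H]2[C@H](O)c2ccc(OCc3ccccc3)c(OC)c2)ccc1OCc1ccccc1 | intermediate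
23 | 4-[(S)-hydroxy{(3R,4S)-4-[(4-hydroxy-3-methoxyphenyl)methyl]oxolan-3-yl}methyl]-2-methoxyphenol | COc1cc(C[C@@H]2COC[C@@H]2[C@H](O)c2ccc(O)c(OC)c2)ccc1O | target

## Step count and risks

Total step count: 14.
Longest linear sequence: 12 steps (1, 2, 3, 5, 6, 7, 9, 10, 11, 12, 13, 14).

**Step 5 (key step).**
- Risk: fluoride may act as a base on the benzylic, vinylogously acidic C7–H. That would cause loss of enantiomeric purity, migration of the double bond out of conjugation, or alkylation of the furanolate by 9. The ylide may also be consumed by self-reaction faster than it adds to a β-substituted, singly activated alkene.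
- Fallback: the same oxolane is built stepwise on the same butenolide, setting out from 7.
- Copper-catalysed conjugate addition of (iPrO)Me2SiCH2MgCl (CuBr·SMe2, Me3SiCl, THF, −78 °C) anti to the aryl group should give the silylmethyl lactone F1.
- Tamao–Fleming oxidation (H2O2, KF, KHCO3, THF/MeOH) should give the hydroxymethyl lactone F2. Its C7–H is no longer acidic.
- Paraformaldehyde and Me3SiCl in CH2Cl2 should convert this into the chloromethyl ether F3.
- LiN(SiMe3)2 in THF at −78 °C then forms C8'–C9' by 5-exo-tet alkylation of the lactone enolate. This can only give the cis-fused bicycle, and the route is rejoined at 11.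

**Step 9.**
- Risk: addition to the crowded amide may be slow, so that enolisation competes and C8' epimerises to the more stable trans series, either at the amide stage or in ketone 17.
- Fallback: the aryl group is introduced by sp3–sp2 cross-coupling on a substrate without any carbonyl group, setting out from 11.
- LiAlH4 (THF, 0 °C) should give the diol F4, and TBSOTf with 2,6-lutidine should give the bis-silyl ether F5.
- HF·pyridine buffered with pyridine (THF, 0 °C) should remove the less hindered primary silyl group to give the primary alcohol F6.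
- Appel-type iodination (I2, PPh3, imidazole) should give the primary iodide F7.
- Kumada-type coupling with slow addition of 16 (FeCl3 (cat.), TMEDA, THF, 0 °C) rejoins the route at 21, so steps 6, 7 and 9–12 are bypassed.

**Step 11.**
- Risk: the silyl group may move from O7 to O7' in the alkoxide. Because the two arenes are identical, this would erode stereochemical purity. The electron-rich benzylic xanthate may also undergo O-to-S rearrangement or elimination.
- Fallback: the radical deoxygenation is replaced by hydrogenolysis of an activated ester, setting out from 18.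
- Acetylation (Ac2O, pyridine, DMAP, CH2Cl2) should give the C7' acetate F8.
- Hydrogenolysis (H2, Pd/C, EtOAc) should remove the benzylic acetate and both benzyl ethers in one operation, while the silyl ether shields O7, giving the O7-silylated bisphenol F9.
- Desilylation with Bu4NF buffered by AcOH (THF, 0 °C), which avoids phenoxide and para-quinone methide formation, rejoins the route at 23.

## Further compounds

F1 | step 5 | (4S,5S)-5-[4-(benzyloxy)-3-methoxyphenyl]-4-{[dimethyl(propan-2-yloxy)silyl]methyl}oxolan-2-one | O=C1C[C@H](C[Si](C)(C)OC(C)C)[C@H](O1)c1ccc(OCc2ccccc2)c(OC)c1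
F2 | step 5 | (4R,5S)-5-[4-(benzyloxy)-3-methoxyphenyl]-4-(hydroxymethyl)oxolan-2-one | O=C1C[C@H](CO)[C@H](O1)c1ccc(OCc2ccccc2)c(OC)c1
F3 | step 5 | (4R,5S)-5-[4-(benzyloxy)-3-methoxyphenyl]-4-[(chloromethoxy)methyl]oxolan-2-one | O=C1C[C@H](COCCl)[C@H](O1)c1ccc(OCc2ccccc2)c(OC)c1
F4 | step 9 | (S)-[4-(benzyloxy)-3-methoxyphenyl][(3R,4R)-4-(hydroxymethyl)oxolan-3-yl]methanol | OC[C@@H]1COC[C@@H]1[C@H](O)c1ccc(OCc2ccccc2)c(OC)c1
F5 | step 9 | bis(tert-butyldimethylsilyl) ether of F4 | CC(C)(C)[Si](C)(C)OC[C@@H]1COC[C@@H]1[C@H](O[Si](C)(C)C(C)(C)C)c1ccc(OCc2ccccc2)c(OC)c1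
F6 | step 9 | O7-mono(tert-butyldimethylsilyl) ether of F4, primary OH free | OC[C@@H]1COC[C@@H]1[C@H](O[Si](C)(C)C(C)(C)C)c1ccc(OCc2ccccc2)c(OC)c1
F7 | step 9 | primary (C7') iodide derived from F6 | IC[C@@H]1COC[C@@H]1[C@H](O[Si](C)(C)C(C)(C)C)c1ccc(OCc2ccccc2)c(OC)c1
F8 | step 11 | C7' acetate of 18 | CC(=O)OC(c1ccc(OCc2ccccc2)c(OC)c1)[C@@H]1COC[C@@H]1[C@H](O[Si](C)(C)C(C)(C)C)c1ccc(OCc2ccccc2)c(OC)c1
F9 | step 11 | O7-(tert-butyldimethylsilyl) ether of 23 | COc1cc(C[C@@H]2COC[C@@H]2[C@H](O[Si](C)(C)C(C)(C)C)c2ccc(O)c(OC)c2)ccc1O
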